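# Synthesis plan for CNP0112262.1, the (2S,3S)-trans-2,3-diaryl-2,3-dihydrobenzofuran

## The problem

The target is a (2S,3S)-trans-2,3-diaryl-2,3-dihydrobenzofuran. Ring B (O1, C2, C3, C3a, C7a) is fused to the phloroglucinol-type ring A (C3a, C4 to C7, C7a), which carries a hydroxyl at C4 and a 6-hydroxybenzofuran-2-yl group at C6; C2 bears a 4-hydroxyphenyl group and C3 a 3,5-dihydroxyphenyl group. The two stereocentres are adjacent and trans, the more stable arrangement, so one centre fixed in absolute terms can dictate the other whenever the second may equilibrate. C2 is the better anchor: C3 becomes epimerisable as soon as it carries a carbonyl group, whereas C2 cannot be corrected without breaking the ring. The weak point is the C2–O1 bond, a benzylic aryl ether para to an oxygen substituent. Acids ionise it, and once the 4-hydroxyphenyl group is free, hot base can expel the ring A phenoxide through a quinone methide. The 2-arylbenzofuran and the polyphenolic rings are easily oxidised, five phenols must be carried protected, and the three oxygens of ring A (ring ether, hydroxyl, and a site that ends as a C–C bond) must be told apart early. The enabling feature is the aryl group on C3: a resorcinol joined through its C5, so that oxygen sits on every second ring carbon counted from the carbon bonded to C3. That is the pattern of a tetraketide folded by aldol condensation with its starter acyl carbon as the point of attachment, so the whole ring can be grown from a carboxyl-derived acyl group on C3.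

## Retrosynthesis

**Ether cleavage (21 from 20).** Target 21 is traced to its tri-O-methyl ether 20 by cutting three O–CH3 bonds. Methyl is the only group that survives every operation of the route (acidic oxidant, hydrogenolysis, amide bases, hot hydroxide). It is removed last because a free 4-hydroxyphenyl group on C2 would make the C2–O1 bond base-labile during the hydrolysis that precedes. The forward step must cleave three aryl methyl ethers without lasting damage at C2.

**Decarboxylation (20 from 18 via 19).** The resorcinol ring of 20 is traced to the isopropylidene-protected resorcylate 18 by restoring a carboxyl carbon ortho to the C3 substituent; the free acid 19 lies between them. The polyketide fold necessarily delivers this carbon, and a β-resorcylic acid loses it easily. The forward step is hydrolysis of the benzodioxinone and protodecarboxylation, with no stereochemical demand because C3 of 18 is not enolisable.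

**Aromatic ring from an open chain (18 from 17).** The benzodioxinone ring of 18 is cut at the bond between its C5 (the carbon bonded to C3 of the dihydrobenzofuran) and C4a, giving diketo-dioxinone 17. The neighbouring cuts would be the C3–aryl bond, which would require arylation of a hindered benzylic stereocentre, or a ring B bond, which carries both aryl groups into the ring-forming step. The chosen cut replaces the second aryl group by an acyl chain, so the stereochemical problem becomes a trans 3-acyl-2-aryl-dihydrobenzofuran whose C3 is under thermodynamic control. The forward step must close through carbon, dehydrate and aromatise at room temperature.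

**Claisen condensation (17 from 13 and 15).** The chain of 17 is cut between the carbonyl carbon bonded to C3 and the neighbouring methylene, giving carboxylic acid 13, activated in the flask as acyl imidazole 16, and keto-dioxinone 15. This places the only carbon–carbon bond to C3's substituent at a carboxyl carbon, the oxidation level the ring contraction below delivers. Compound 15 comes in one step from the catalogue dioxinone 14. The forward reaction must acylate the terminal carbon of the dianion of 15 without opening ring B.

**Benzofuran attachment (13 from 10 and 11).** Acid 13 comes from ester 12, which is cut at the bond between C6 of ring A and C2 of the benzofuran, giving aryl triflate 10 and boronic acid 11. The coupling is placed after the oxidative step because the electron-rich benzofuran would not survive it. It uses an oxygen of ring A as the handle because that ring originates from a phloroglucinol. Triflate 10 comes from phenol 9, and 9 from benzyl ether 8; benzyl is the one ether that can be removed beside methyl ethers.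

**Ring contraction (8 from 7).** In 8 the C3–C3a bond is cut and C3a is reconnected to the ester carbon, which gives flavanone 7. A dihydrobenzofuran with two stereocentres becomes a flavanone with one, and flavanones are well served by catalytic asymmetric synthesis. The neighbouring way to 8, carbene C–H insertion, needs a longer aryl diazoacetate synthesis and is kept as a fallback. The forward step must move the ring A carbon and not the C2 aryl group, give the trans ester, and leave C2 untouched.

**Aryl addition (7 from 5 and 6).** The C2–aryl bond of 7 is cut to chromone 5 and boronic acid 6. An enantioselective conjugate addition sets the only stereocentre the route has to create by reagent control.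

**Ring A differentiation (5 from 1).** Chromone 5 comes from acetophenone 3 by adding one carbon through enaminone 4. Compound 3 comes from 2 by methylation, and 2 from 2,4,6-trihydroxyacetophenone 1 by benzylation. The three oxygens of 1 are differentiated by acidity and hydrogen bonding alone.

## Roads not taken

**Alternative 1:** The cut is the C2–C3 bond. Ring B is closed by insertion of a diaryl carbene centred on the future C3 into the benzylic C–H bond of a 4-methoxybenzyl aryl ether. Hydrazone A2, [4-bromo-2-methoxy-6-(4-methoxybenzyloxy)phenyl](3,5-dimethoxyphenyl)methanone hydrazone, is oxidised by MnO2 and decomposed in the same flask by Rh2(R-PTAD)4 or its enantiomer. The product is cis-dihydrobenzofuran A1, (2R,3S)-6-bromo-3-(3,5-dimethoxyphenyl)-4-methoxy-2-(4-methoxyphenyl)-2,3-dihydro-1-benzofuran, with both stereocentres set by the catalyst. Acid-mediated inversion of C2 to the trans series, coupling of the bromide with 11 and ether cleavage would finish.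
- Merits: it is the shortest of the routes considered, it is convergent, and a single catalytic step controls both centres.
- Weak points: the carbene carbon lies between two ortho oxygen substituents of ring A, so formation of A2 from a doubly ortho-substituted diaryl ketone and its oxidation are hindered. The ortho methoxy group offers a second, if less activated, site for 1,5-insertion. The catalyst gives the cis isomer, so the trans target is reached only by ionising the C2–O1 bond on purpose, with C3 as the sole carrier of chirality. Five methyl ethers must be cleaved at the end.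
- Comparison: in step count this road is clearly better. The chosen plan offers a trans relationship that arises directly under thermodynamic control, no hindered hydrazone, and steps that each have close precedent on the functional pattern at hand.

**Alternative 2:** The cut removes three bonds of ring A (C3a–C7a, C4–C5 and C7–C7a). Heating cyclobutenone A5, 3-(6-methoxy-1-benzofuran-2-yl)cyclobut-2-en-1-one, with the chiral siloxyalkyne A4 starts a cascade of four-electron ring opening, [2+2] cycloaddition, a second ring opening and six-electron closure. It should give A3, the ring A phenol with the future O1 free, the C4 oxygen silylated and the side chain intact. Ring B would then be closed by acid-mediated loss of the benzylic silyloxy group, trans by thermodynamics.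
- Merits: the substitution of ring A follows from connectivity alone, its oxygens are differentiated automatically, and the benzofuran arrives without a cross-coupling or a benzyl/triflate detour.
- Weak points: A4 must carry the C3 stereocentre, which is propargylic and benzylic and therefore at risk at benzannulation temperatures. Its carbinol centre is lost in the cationic closure, so the effort of setting it is wasted. Neither A4 nor A5 has a catalogue origin, and each needs several steps. Branching next to the alkyne slows the cycloaddition.
- Comparison: both plans build an aromatic ring from an open chain, and this one is the more convergent at ring A. The chosen plan starts from bought building blocks, builds its ring at room temperature, and places its stereocentre by catalysis on a simple chromone.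

**Alternative 3:** The cut removes C2–C3 and O1–C2. Cs2CO3 converts sulfone A7, 2-[(3,5-dimethoxyphenyl)(4-methylbenzenesulfonyl)methyl]-3-methoxy-5-(6-methoxy-1-benzofuran-2-yl)phenol, into an ortho-quinone methide by loss of sulfinate. The ylide from thiolanium salt A8, trans-1-(4-methoxybenzyl)-2,5-dimethylthiolan-1-ium tetrafluoroborate as the enantiomer chosen to give A6, adds to the exocyclic carbon (future C3), and the phenoxide displaces the sulfide. The product is A6, the trans pentamethyl ether of the target, one step from the natural product.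
- Merits: it is the most convergent road, it gives the trans isomer directly, and it forms two bonds and both stereocentres at once.
- Weak points: absolute control rests on a stoichiometric chiral sulfide transferring a semi-stabilised benzyl group to a quinone methide whose reacting carbon carries an aryl group and is flanked by the C4 methoxy group. Precedent for high enantioselectivity with this combination is thin, and reversible ylide addition can erode it. A7 requires selective functionalisation of a 3,5-disubstituted phenol at the position between hydroxyl and methoxy, with two other activated positions open.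
- Comparison: if enantiocontrol were secured this road would be shorter and better. The chosen plan takes its absolute configuration from a catalytic reaction of established scope on chromones and its relative configuration from thermodynamics.

Key step: step 12

Assumption: the sense of induction in step 4 is taken from the model for cyclic enones, which assigns the (R)-configured pyridine–oxazoline ligand to the (2S)-flavanone; should the sense be opposite, the enantiomeric ligand is used and nothing else changes.

## Route

Step 1
Reactants: 1 2,4,6-trihydroxyacetophenone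
Product: 2 1-[4-(benzyloxy)-2,6-dihydroxyphenyl]ethan-1-one
Conditions: BnBr (1.0 equiv), K2CO3, DMF, rt
Reagents that add atoms: benzyl bromide, BrCc1ccccc1
Why: Williamson etherification; the 4-hydroxyl is the only one not hydrogen-bonded to the ketone and is the most acidic, so one equivalent of halide should alkylate it first.

Step 2
Reactants: 2 1-[4-(benzyloxy)-2,6-dihydroxyphenyl]ethan-1-one
Product: 3 1-[4-(benzyloxy)-2-hydroxy-6-methoxyphenyl]ethan-1-one
Conditions: Me2SO4 (1.05 equiv), K2CO3, acetone, reflux
Reagents that add atoms: dimethyl sulfate, COS(=O)(=O)OC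
Why: Williamson methylation of one of two equivalent ortho hydroxyls; the remaining one is held in a strong hydrogen bond to the carbonyl group and should resist a second alkylation.

Step 3
Reactants: 3 1-[4-(benzyloxy)-2-hydroxy-6-methoxyphenyl]ethan-1-one
Product: 5 7-(benzyloxy)-5-methoxy-4H-chromen-4-one, via enaminone 4 (not isolated)
Conditions: Me2NCH(OMe)2, toluene, 100 °C; then conc. HCl, CH2Cl2, 40 °C
Reagents that add atoms: N,N-dimethylformamide dimethyl acetal, COC(OC)N(C)C
Why: Enaminone condensation at the acetyl methyl group followed by acid-promoted conjugate addition of the phenol and loss of dimethylamine, the standard chromone synthesis from 2-hydroxyacetophenones.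

Step 4
Reactants: 5 7-(benzyloxy)-5-methoxy-4H-chromen-4-one; 6 4-methoxyphenylboronic acid
Product: 7 (2S)-7-(benzyloxy)-5-methoxy-2-(4-methoxyphenyl)-2,3-dihydro-4H-chromen-4-one
Conditions: Pd(OCOCF3)2 (5 mol%), (R)-t-BuPyOx [(R)-4-tert-butyl-2-(pyridin-2-yl)-4,5-dihydro-1,3-oxazole] (6 mol%), NH4PF6 (30 mol%), H2O (5 equiv), ClCH2CH2Cl, 60 °C
Reagents that add atoms: none
Why: Enantioselective conjugate addition of an arylboronic acid to a chromone under cationic divalent palladium catalysis: transmetalation, insertion of the C2=C3 bond into the aryl–palladium bond and protonolysis of the palladium enolate. The pyridine–oxazoline ligand shields one face of the bound enone and so sets C2 as S.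

Step 5
Reactants: 7 (2S)-7-(benzyloxy)-5-methoxy-2-(4-methoxyphenyl)-2,3-dihydro-4H-chromen-4-one
Product: 8 methyl (2S,3S)-6-(benzyloxy)-4-methoxy-2-(4-methoxyphenyl)-2,3-dihydro-1-benzofuran-3-carboxylate
Conditions: PhI(OAc)2 (1.2 equiv), H2SO4, HC(OMe)3, 0 °C to rt
Reagents that add atoms: trimethyl orthoformate, COC(OC)OC
Why: Oxidative ring contraction of a flavanone by hypervalent iodine: the enol ether formed in the orthoformate is attacked at C3 anti to the C2 aryl group, and the electron-rich ring A carbon C4a then migrates from C4 to C3 with loss of iodobenzene, leaving C4 as a dimethoxycarbenium ion that ends as the methyl ester. C2 is not involved and should stay S; anti attack followed by migration with inversion sets the new C3 centre trans to the C2 aryl group, which is also the thermodynamic arrangement.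

Step 6
Reactants: 8 methyl (2S,3S)-6-(benzyloxy)-4-methoxy-2-(4-methoxyphenyl)-2,3-dihydro-1-benzofuran-3-carboxylate
Product: 9 methyl (2S,3S)-6-hydroxy-4-methoxy-2-(4-methoxyphenyl)-2,3-dihydro-1-benzofuran-3-carboxylate
Conditions: H2 (1 atm), Pd/C, EtOAc, rt
Reagents that add atoms: none
Why: Hydrogenolysis of a benzyl aryl ether; under neutral conditions at one atmosphere the O-benzyl bond should cleave well before the ring C2–O1 bond, which is the less accessible benzylic ether.

Step 7
Reactants: 9 methyl (2S,3S)-6-hydroxy-4-methoxy-2-(4-methoxyphenyl)-2,3-dihydro-1-benzofuran-3-carboxylate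
Product: 10 methyl (2S,3S)-4-methoxy-2-(4-methoxyphenyl)-6-[(trifluoromethanesulfonyl)oxy]-2,3-dihydro-1-benzofuran-3-carboxylate
Conditions: Tf2O, pyridine, CH2Cl2, 0 °C
Reagents that add atoms: trifluoromethanesulfonic anhydride, O=S(=O)(OS(=O)(=O)C(F)(F)F)C(F)(F)F
Why: O-Sulfonylation of an unhindered phenol; pyridine is too weak a base to disturb C3.

Step 8
Reactants: 10 methyl (2S,3S)-4-methoxy-2-(4-methoxyphenyl)-6-[(trifluoromethanesulfonyl)oxy]-2,3-dihydro-1-benzofuran-3-carboxylate; 11 (6-methoxy-1-benzofuran-2-yl)boronic acid
Product: 12 methyl (2S,3S)-4-methoxy-6-(6-methoxy-1-benzofuran-2-yl)-2-(4-methoxyphenyl)-2,3-dihydro-1-benzofuran-3-carboxylate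
Conditions: Pd(OAc)2 (3 mol%), SPhos (6 mol%), K3PO4, THF/H2O, 40 °C; 11 (1.5 equiv)
Reagents that add atoms: none
Why: Suzuki–Miyaura coupling of an aryl triflate flanked by two hydrogens; the electron-rich biarylphosphine allows a low temperature, which limits protodeboronation of the 2-benzofuranylboronic acid. Any base-induced exchange at C3 returns the trans ester.

Step 9
Reactants: 12 methyl (2S,3S)-4-methoxy-6-(6-methoxy-1-benzofuran-2-yl)-2-(4-methoxyphenyl)-2,3-dihydro-1-benzofuran-3-carboxylate
Product: 13 (2S,3S)-4-methoxy-6-(6-methoxy-1-benzofuran-2-yl)-2-(4-methoxyphenyl)-2,3-dihydro-1-benzofuran-3-carboxylic acid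
Conditions: LiOH, THF/MeOH/H2O, 40 °C; then aq HCl to pH 3
Reagents that add atoms: lithium hydroxide, [Li+].[OH-]
Why: Ester saponification; the trans acid is the thermodynamic isomer, and expulsion of the ring A phenoxide from the ester enolate is the reverse of a 5-endo-trig closure and should be slow, so C2 is kept.

Step 10
Reactants: 14 2,2,6-trimethyl-4H-1,3-dioxin-4-one
Product: 15 2,2-dimethyl-6-(2-oxopropyl)-4H-1,3-dioxin-4-one
Conditions: LiN(SiMe3)2, THF, −78 °C; AcCl (0.5 equiv), −78 to −20 °C
Reagents that add atoms: acetyl chloride, CC(=O)Cl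
Why: C-Acylation of the vinylogous lithium enolate of the dioxinone at its γ-carbon (crossed Claisen condensation); the enolate is used in excess because the more acidic product consumes a second equivalent, and the surplus is recovered as 14.

Step 11
Reactants: 13 (2S,3S)-4-methoxy-6-(6-methoxy-1-benzofuran-2-yl)-2-(4-methoxyphenyl)-2,3-dihydro-1-benzofuran-3-carboxylic acid; 15 2,2-dimethyl-6-(2-oxopropyl)-4H-1,3-dioxin-4-one
Product: 17 6-{4-[(2S,3S)-4-methoxy-6-(6-methoxy-1-benzofuran-2-yl)-2-(4-methoxyphenyl)-2,3-dihydro-1-benzofuran-3-yl]-2,4-dioxobutyl}-2,2-dimethyl-4H-1,3-dioxin-4-one, via acyl imidazole 16 (not isolated)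
Conditions: 13, CDI, THF, rt; added to 15 (3 equiv), LiN(iPr)2 (6 equiv), Et2Zn (3 equiv), THF, −78 to −20 °C; aq HCl (pH 3), 0 °C
Reagents that add atoms: none
Why: Crossed Claisen condensation of a keto-dioxinone dianion with an activated acid: the second deprotonation of 15 occurs at the terminal methyl group, and this more reactive carbon attacks the acyl imidazole. Zinc tempers the basicity of the dianion toward the C3 hydrogen, and the excess dianion absorbs the imidazole set free in the activation; C3 stays trans for thermodynamic reasons.

Step 12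
Reactants: 17 6-{4-[(2S,3S)-4-methoxy-6-(6-methoxy-1-benzofuran-2-yl)-2-(4-methoxyphenyl)-2,3-dihydro-1-benzofuran-3-yl]-2,4-dioxobutyl}-2,2-dimethyl-4H-1,3-dioxin-4-one
Product: 18 7-hydroxy-5-[(2S,3S)-4-methoxy-6-(6-methoxy-1-benzofuran-2-yl)-2-(4-methoxyphenyl)-2,3-dihydro-1-benzofuran-3-yl]-2,2-dimethyl-4H-1,3-benzodioxin-4-one
Conditions: Et3N, CH2Cl2, rt
Reagents that add atoms: none
Why: Et3N removes a proton from the methylene next to the dioxinone, and the vinylogous enolate is nucleophilic at the dioxinone α-carbon (C5 of the dioxinone ring). This carbon adds to the ketone carbon bonded to C3 in an intramolecular aldol reaction, the only closure that gives a six-membered carbocycle; it is a 6-(enolexo)-exo-trig closure and favoured. Elimination of water and enolisation of the remaining ring ketone then give the aromatic 7-hydroxybenzodioxinone, so one ring bond (C5–C4a of the new ring) and one ring form and no stereocentre is created. The closest known reaction type is the amine-mediated cycloaromatisation of diketo-dioxinones to isopropylidene-protected 6-substituted β-resorcylates. The step needs cyclisation through carbon and not through oxygen to a pyranone, which follows thermal loss of acetone from the dioxinone; working at room temperature keeps the dioxinone intact and secures this. It also needs C3, which is α to the reacting ketone, to stay S: the trans arrangement beside the C2 aryl group is the thermodynamic one, so enolisation toward C3 returns the same isomer, and ring opening from that enol is the reverse of a 5-endo-trig closure and stereoelectronically slow. After this step C3 is no longer enolisable.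

Step 13
Reactants: 18 7-hydroxy-5-[(2S,3S)-4-methoxy-6-(6-methoxy-1-benzofuran-2-yl)-2-(4-methoxyphenyl)-2,3-dihydro-1-benzofuran-3-yl]-2,2-dimethyl-4H-1,3-benzodioxin-4-one
Product: 20 5-[(2S,3S)-4-methoxy-6-(6-methoxy-1-benzofuran-2-yl)-2-(4-methoxyphenyl)-2,3-dihydro-1-benzofuran-3-yl]benzene-1,3-diol, via resorcylic acid 19 (not isolated)
Conditions: aq KOH, DMSO, 80 °C, argon; then AcOH to pH 4–5, 100 °C
Reagents that add atoms: none
Why: Saponification of the aryl ester and ketal of the benzodioxinone, then protodecarboxylation of the β-resorcylic acid by ipso protonation of the electron-rich ring. The C2 aryl group is still a methyl ether, so no quinone methide can form in the hot base, and C3 has no acidic hydrogen.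

Step 14
Reactants: 20 5-[(2S,3S)-4-methoxy-6-(6-methoxy-1-benzofuran-2-yl)-2-(4-methoxyphenyl)-2,3-dihydro-1-benzofuran-3-yl]benzene-1,3-diol
Product: 21 5-[(2S,3S)-4-hydroxy-6-(6-hydroxy-1-benzofuran-2-yl)-2-(4-hydroxyphenyl)-2,3-dihydro-1-benzofuran-3-yl]benzene-1,3-diol
Conditions: BBr3 (excess), CH2Cl2, −78 to 0 °C; then MeOH, H2O
Reagents that add atoms: none
Why: Lewis-acid cleavage of aryl methyl ethers: boron binds each ether oxygen and bromide removes the methyl group by SN2. C3 is configurationally fixed and no internal nucleophile other than the ring A oxygen can reach C2, so any reversible opening at C2 should re-close to the trans isomer.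

## Compound list

1 | 2,4,6-trihydroxyacetophenone | CC(=O)c1c(O)cc(O)cc1O | starting material
2 | 1-[4-(benzyloxy)-2,6-dihydroxyphenyl]ethan-1-one | CC(=O)c1c(O)cc(OCc2ccccc2)cc1O | intermediate
3 | 1-[4-(benzyloxy)-2-hydroxy-6-methoxyphenyl]ethan-1-one | CC(=O)c1c(O)cc(OCc2ccccc2)cc1OC | intermediate
4 | (E)-1-[4-(benzyloxy)-2-hydroxy-6-methoxyphenyl]-3-(dimethylamino)prop-2-en-1-one | CN(C)/C=C/C(=O)c1c(O)cc(OCc2ccccc2)cc1OC | intermediate (not isolated)
5 | 7-(benzyloxy)-5-methoxy-4H-chromen-4-one | COc1cc(OCc2ccccc2)cc2occc(=O)c12 | intermediate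
6 | 4-methoxyphenylboronic acid | COc1ccc(B(O)O)cc1 | starting material
7 | (2S)-7-(benzyloxy)-5-methoxy-2-(4-methoxyphenyl)-2,3-dihydro-4H-chromen-4-one | COc1ccc([C@H]2Oc3cc(OCc4ccccc4)cc(OC)c3C(=O)C2)cc1 | intermediate
8 | methyl (2S,3S)-6-(benzyloxy)-4-methoxy-2-(4-methoxyphenyl)-2,3-dihydro-1-benzofuran-3-carboxylate (trans) | COc1ccc([C@H]2Oc3cc(OCc4ccccc4)cc(OC)c3[C@@H]2C(=O)OC)cc1 | intermediate
9 | methyl (2S,3S)-6-hydroxy-4-methoxy-2-(4-methoxyphenyl)-2,3-dihydro-1-benzofuran-3-carboxylate | COc1ccc([C@H]2Oc3cc(O)cc(OC)c3[C@@H]2C(=O)OC)cc1 | intermediate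
10 | methyl (2S,3S)-4-methoxy-2-(4-methoxyphenyl)-6-[(trifluoromethanesulfonyl)oxy]-2,3-dihydro-1-benzofuran-3-carboxylate | COc1ccc([C@H]2Oc3cc(OS(=O)(=O)C(F)(F)F)cc(OC)c3[C@@H]2C(=O)OC)cc1 | intermediate
11 | (6-methoxy-1-benzofuran-2-yl)boronic acid | COc1ccc2cc(B(O)O)oc2c1 | starting material
12 | methyl (2S,3S)-4-methoxy-6-(6-methoxy-1-benzofuran-2-yl)-2-(4-methoxyphenyl)-2,3-dihydro-1-benzofuran-3-carboxylate | COc1ccc([C@H]2Oc3cc(-c4cc5ccc(OC)cc5o4)cc(OC)c3[C@@H]2C(=O)OC)cc1 | intermediate
13 | (2S,3S)-4-methoxy-6-(6-methoxy-1-benzofuran-2-yl)-2-(4-methoxyphenyl)-2,3-dihydro-1-benzofuran-3-carboxylic acid | COc1ccc([C@H]2Oc3cc(-c4cc5ccc(OC)cc5o4)cc(OC)c3[C@@H]2C(=O)O)cc1 | intermediate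
14 | 2,2,6-trimethyl-4H-1,3-dioxin-4-one | CC1=CC(=O)OC(C)(C)O1 | starting material
15 | 2,2-dimethyl-6-(2-oxopropyl)-4H-1,3-dioxin-4-one | CC(=O)CC1=CC(=O)OC(C)(C)O1 | intermediate
16 | (1H-imidazol-1-yl)[(2S,3S)-4-methoxy-6-(6-methoxy-1-benzofuran-2-yl)-2-(4-methoxyphenyl)-2,3-dihydro-1-benzofuran-3-yl]methanone | COc1ccc([C@H]2Oc3cc(-c4cc5ccc(OC)cc5o4)cc(OC)c3[C@@H]2C(=O)n2ccnc2)cc1 | intermediate (not isolated)
17 | 6-{4-[(2S,3S)-4-methoxy-6-(6-methoxy-1-benzofuran-2-yl)-2-(4-methoxyphenyl)-2,3-dihydro-1-benzofuran-3-yl]-2,4-dioxobutyl}-2,2-dimethyl-4H-1,3-dioxin-4-one | COc1ccc([C@H]2Oc3cc(-c4cc5ccc(OC)cc5o4)cc(OC)c3[C@@H]2C(=O)CC(=O)CC2=CC(=O)OC(C)(C)O2)cc1 | intermediate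
18 | 7-hydroxy-5-[(2S,3S)-4-methoxy-6-(6-methoxy-1-benzofuran-2-yl)-2-(4-methoxyphenyl)-2,3-dihydro-1-benzofuran-3-yl]-2,2-dimethyl-4H-1,3-benzodioxin-4-one | COc1ccc([C@H]2Oc3cc(-c4cc5ccc(OC)cc5o4)cc(OC)c3[C@@H]2c2cc(O)cc3OC(C)(C)OC(=O)c23)cc1 | intermediate
19 | 2,4-dihydroxy-6-[(2S,3S)-4-methoxy-6-(6-methoxy-1-benzofuran-2-yl)-2-(4-methoxyphenyl)-2,3-dihydro-1-benzofuran-3-yl]benzoic acid | COc1ccc([C@H]2Oc3cc(-c4cc5ccc(OC)cc5o4)cc(OC)c3[C@@H]2c2cc(O)cc(O)c2C(=O)O)cc1 | intermediate (not isolated)
20 | 5-[(2S,3S)-4-methoxy-6-(6-methoxy-1-benzofuran-2-yl)-2-(4-methoxyphenyl)-2,3-dihydro-1-benzofuran-3-yl]benzene-1,3-diol | COc1ccc([C@H]2Oc3cc(-c4cc5ccc(OC)cc5o4)cc(OC)c3[C@@H]2c2cc(O)cc(O)c2)cc1 | intermediate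
21 | 5-[(2S,3S)-4-hydroxy-6-(6-hydroxy-1-benzofuran-2-yl)-2-(4-hydroxyphenyl)-2,3-dihydro-1-benzofuran-3-yl]benzene-1,3-diol | Oc1ccc([C@H]2Oc3cc(-c4cc5ccc(O)cc5o4)cc(O)c3[C@@H]2c2cc(O)cc(O)c2)cc1 | target

## Step count and least certain steps

Total: 14 steps. Longest linear sequence: 13 steps (steps 1 to 9 and 11 to 14); step 10 is a one-step side branch.

**Step 12 (key step).**
- Risk: dehydration at the hindered carbon bonded to C3 may be slow, so the aldol adduct stalls or the chain diverts into retro-Claisen cleavage or cyclisation through oxygen. A smaller risk is proton exchange at C3 giving some cis material. Any cis isomer must be removed at 18, because later ionisation at C2 would turn it into the enantiomer of the target.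
- Fallback, from 17 back to 20: 17 is heated with methanol in toluene at about 100 °C, so that the dioxinone is opened on purpose by loss of acetone and the acylketene is trapped as methyl 7-[(2S,3S)-4-methoxy-6-(6-methoxy-1-benzofuran-2-yl)-2-(4-methoxyphenyl)-2,3-dihydro-1-benzofuran-3-yl]-3,5,7-trioxoheptanoate F1. Cs2CO3 in methanol and then acetic acid should fold this freely rotating triketo ester by aldol condensation and aromatise it to methyl 2,4-dihydroxy-6-[(2S,3S)-4-methoxy-6-(6-methoxy-1-benzofuran-2-yl)-2-(4-methoxyphenyl)-2,3-dihydro-1-benzofuran-3-yl]benzoate F2. Hydrolysis and decarboxylation under the conditions of step 13 return the route at 20.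

**Step 5.**
- Risk: the oxidation may leave the intended path. The 4-methoxyphenyl group stabilises positive charge at C2, which favours its own 1,2-shift, dehydrogenation to the flavone or methoxylation at C3. The iodine reagent may attack the very electron-rich ring A. The acidic medium may open and re-close the pyranone ring before oxidation and so erode the configuration at C2.
- Fallback, from 3 back to 8, by carbene C–H insertion:
  - 3 is alkylated with 4-methoxybenzyl chloride (K2CO3, DMF) to 1-{4-(benzyloxy)-2-methoxy-6-[(4-methoxybenzyl)oxy]phenyl}ethan-1-one F3.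
  - Oxidative 1,2-aryl shift of the methyl ketone with Tl(NO3)3 in MeOH/HC(OMe)3 gives methyl 2-{4-(benzyloxy)-2-methoxy-6-[(4-methoxybenzyl)oxy]phenyl}acetate F4.
  - Diazo transfer (4-acetamidobenzenesulfonyl azide, DBU, MeCN) gives methyl 2-{4-(benzyloxy)-2-methoxy-6-[(4-methoxybenzyl)oxy]phenyl}-2-diazoacetate F5.
  - Rh2(S-PTTL)4 (dirhodium tetrakis[N-phthaloyl-(S)-tert-leucinate]) or its enantiomer, whichever sets C2 as S, inserts the carbene into the benzylic ether C–H bond to give the cis ester, methyl (2S,3R)-6-(benzyloxy)-4-methoxy-2-(4-methoxyphenyl)-2,3-dihydro-1-benzofuran-3-carboxylate F6.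
  - NaOMe in MeOH epimerises C3 to the trans ester 8.

**Step 4.**
- Risk: the chromone carries two donor groups, one of them peri to the carbonyl group, so insertion may be slow and protodeboronation of 6 may outrun it. Facial discrimination may fall short on this substitution pattern.
- Fallback, from 3 back to 7, by resolution in place of asymmetric catalysis: Claisen–Schmidt condensation of 3 with 4-methoxybenzaldehyde (KOH, EtOH) gives (E)-1-[4-(benzyloxy)-2-hydroxy-6-methoxyphenyl]-3-(4-methoxyphenyl)prop-2-en-1-one F7. NaOAc in refluxing EtOH cyclises it to racemic 7-(benzyloxy)-5-methoxy-2-(4-methoxyphenyl)-2,3-dihydro-4H-chromen-4-one F8. Preparative chromatography on a polysaccharide chiral phase gives 7. The unwanted (2R)-7-(benzyloxy)-5-methoxy-2-(4-methoxyphenyl)-2,3-dihydro-4H-chromen-4-one F9 is returned to the racemate with base and recycled.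

**Step 11.**
- Risk: proton transfer from C3 of the acyl imidazole to the strongly basic dianion may compete with addition at the hindered acyl carbon, returning acid 13. O-acylation or reaction at the central carbon may also occur.
- Fallback, from 13 and 14 back to 17, by soft enolisation:
  - 13 is converted with oxalyl chloride (cat. DMF) into (2S,3S)-4-methoxy-6-(6-methoxy-1-benzofuran-2-yl)-2-(4-methoxyphenyl)-2,3-dihydro-1-benzofuran-3-carbonyl chloride F10.
  - 14 is acylated (LiN(SiMe3)2, then monoallyl malonyl chloride) to allyl 4-(2,2-dimethyl-4-oxo-4H-1,3-dioxin-6-yl)-3-oxobutanoate F11.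
  - MgCl2 and pyridine join the two at the carbon between ketone and ester to give allyl 2-{[(2S,3S)-4-methoxy-6-(6-methoxy-1-benzofuran-2-yl)-2-(4-methoxyphenyl)-2,3-dihydro-1-benzofuran-3-yl]carbonyl}-4-(2,2-dimethyl-4-oxo-4H-1,3-dioxin-6-yl)-3-oxobutanoate F12.
  - Pd(PPh3)4, a zerovalent palladium catalyst, with morpholine removes the allyl group and the ester carbon as carbon dioxide, which gives 17.

**Step 14.**
- Risk: the Lewis acid may ionise the C2–O1 bond before or while the ethers are cleaved, leading to epimerisation at C2, proton loss from C3 with irreversible ring opening, or incomplete cleavage of the hindered C4 ether if the reaction is kept cold.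
- Fallback, from 20 to 21 without new intermediates: the ethers are cleaved from the basic side by SN2 attack of LiPPh2 on the methyl groups in THF at or below reflux. O1 is never activated, and the temperature stays below that at which a 4-oxidophenyl group expels the ring A phenoxide.

## Further compounds

F1 | step 12 | methyl 7-[(2S,3S)-4-methoxy-6-(6-methoxy-1-benzofuran-2-yl)-2-(4-methoxyphenyl)-2,3-dihydro-1-benzofuran-3-yl]-3,5,7-trioxoheptanoate | COc1ccc([C@H]2Oc3cc(-c4cc5ccc(OC)cc5o4)cc(OC)c3[C@@H]2C(=O)CC(=O)CC(=O)CC(=O)OC)cc1
F2 | step 12 | methyl 2,4-dihydroxy-6-[(2S,3S)-4-methoxy-6-(6-methoxy-1-benzofuran-2-yl)-2-(4-methoxyphenyl)-2,3-dihydro-1-benzofuran-3-yl]benzoate | COc1ccc([C@H]2Oc3cc(-c4cc5ccc(OC)cc5o4)cc(OC)c3[C@@H]2c2cc(O)cc(O)c2C(=O)OC)cc1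
F3 | step 5 | 1-{4-(benzyloxy)-2-methoxy-6-[(4-methoxybenzyl)oxy]phenyl}ethan-1-one | COc1ccc(COc2cc(OCc3ccccc3)cc(OC)c2C(C)=O)cc1
F4 | step 5 | methyl 2-{4-(benzyloxy)-2-methoxy-6-[(4-methoxybenzyl)oxy]phenyl}acetate | COc1ccc(COc2cc(OCc3ccccc3)cc(OC)c2CC(=O)OC)cc1
F5 | step 5 | methyl 2-{4-(benzyloxy)-2-methoxy-6-[(4-methoxybenzyl)oxy]phenyl}-2-diazoacetate | COc1ccc(COc2cc(OCc3ccccc3)cc(OC)c2C(=[N+]=[N-])C(=O)OC)cc1
F6 | step 5 | methyl (2S,3R)-6-(benzyloxy)-4-methoxy-2-(4-methoxyphenyl)-2,3-dihydro-1-benzofuran-3-carboxylate (cis) | COc1ccc([C@H]2Oc3cc(OCc4ccccc4)cc(OC)c3[C@H]2C(=O)OC)cc1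
F7 | step 4 | (E)-1-[4-(benzyloxy)-2-hydroxy-6-methoxyphenyl]-3-(4-methoxyphenyl)prop-2-en-1-one | COc1ccc(/C=C/C(=O)c2c(O)cc(OCc3ccccc3)cc2OC)cc1
F8 | step 4 | racemic 7-(benzyloxy)-5-methoxy-2-(4-methoxyphenyl)-2,3-dihydro-4H-chromen-4-one | COc1ccc(C2Oc3cc(OCc4ccccc4)cc(OC)c3C(=O)C2)cc1
F9 | step 4 | (2R)-7-(benzyloxy)-5-methoxy-2-(4-methoxyphenyl)-2,3-dihydro-4H-chromen-4-one | COc1ccc([C@@H]2Oc3cc(OCc4ccccc4)cc(OC)c3C(=O)C2)cc1
F10 | step 11 | (2S,3S)-4-methoxy-6-(6-methoxy-1-benzofuran-2-yl)-2-(4-methoxyphenyl)-2,3-dihydro-1-benzofuran-3-carbonyl chloride | COc1ccc([C@H]2Oc3cc(-c4cc5ccc(OC)cc5o4)cc(OC)c3[C@@H]2C(Cl)=O)cc1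
F11 | step 11 | allyl 4-(2,2-dimethyl-4-oxo-4H-1,3-dioxin-6-yl)-3-oxobutanoate | C=CCOC(=O)CC(=O)CC1=CC(=O)OC(C)(C)O1
F12 | step 11 | allyl 2-{[(2S,3S)-4-methoxy-6-(6-methoxy-1-benzofuran-2-yl)-2-(4-methoxyphenyl)-2,3-dihydro-1-benzofuran-3-yl]carbonyl}-4-(2,2-dimethyl-4-oxo-4H-1,3-dioxin-6-yl)-3-oxobutanoate (configuration at the acylated carbon undefined, largely enolised) | COc1ccc([C@H]2Oc3cc(-c4cc5ccc(OC)cc5o4)cc(OC)c3[C@@H]2C(=O)C(C(=O)OCC=C)C(=O)CC2=CC(=O)OC(C)(C)O2)cc1
F0 | step 14 | none | none
A1 | alternative 1 | (2R,3S)-6-bromo-3-(3,5-dimethoxyphenyl)-4-methoxy-2-(4-methoxyphenyl)-2,3-dihydro-1-benzofuran (cis) | COc1ccc([C@@H]2Oc3cc(Br)cc(OC)c3[C@@H]2c2cc(OC)cc(OC)c2)cc1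
A2 | alternative 1 | [4-bromo-2-methoxy-6-(4-methoxybenzyloxy)phenyl](3,5-dimethoxyphenyl)methanone hydrazone | COc1ccc(COc2cc(Br)cc(OC)c2C(=NN)c2cc(OC)cc(OC)c2)cc1
A3 | alternative 2 | 2-[2-(tert-butyldimethylsilyloxy)-1-(3,5-dimethoxyphenyl)-2-(4-methoxyphenyl)ethyl]-5-(6-methoxy-1-benzofuran-2-yl)-3-(triisopropylsilyloxy)phenol, configuration as in the SMILES | CC(C)[Si](C(C)C)(C(C)C)Oc1cc(-c2cc3ccc(OC)cc3o2)cc(O)c1[C@@H]([C@H](O[Si](C)(C)C(C)(C)C)c1ccc(OC)cc1)c1cc(OC)cc(OC)c1
A4 | alternative 2 | triisopropyl{[4-(tert-butyldimethylsilyloxy)-3-(3,5-dimethoxyphenyl)-4-(4-methoxyphenyl)but-1-yn-1-yl]oxy}silane, configuration as in the SMILES | CC(C)[Si](C(C)C)(C(C)C)OC#C[C@@H]([C@H](O[Si](C)(C)C(C)(C)C)c1ccc(OC)cc1)c1cc(OC)cc(OC)c1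
A5 | alternative 2 | 3-(6-methoxy-1-benzofuran-2-yl)cyclobut-2-en-1-one | COc1ccc2cc(C3=CC(=O)C3)oc2c1
A6 | alternative 3 | (2S,3S)-3-(3,5-dimethoxyphenyl)-4-methoxy-6-(6-methoxy-1-benzofuran-2-yl)-2-(4-methoxyphenyl)-2,3-dihydro-1-benzofuran (trans) | COc1ccc([C@H]2Oc3cc(-c4cc5ccc(OC)cc5o4)cc(OC)c3[C@@H]2c2cc(OC)cc(OC)c2)cc1
A7 | alternative 3 | 2-[(3,5-dimethoxyphenyl)(4-methylbenzenesulfonyl)methyl]-3-methoxy-5-(6-methoxy-1-benzofuran-2-yl)phenol | COc1cc(-c2cc3ccc(OC)cc3o2)cc(O)c1C(c1cc(OC)cc(OC)c1)S(=O)(=O)c1ccc(C)cc1
A8 | alternative 3 | trans-1-(4-methoxybenzyl)-2,5-dimethylthiolan-1-ium tetrafluoroborate (one enantiomer; the SMILES omits its configuration) | CC1CCC(C)[S+]1Cc1ccc(OC)cc1.F[B-](F)(F)F
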